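**Target as read from the SMILES:** (2R,3S)-3-(3,4-dimethoxyphenyl)-2-[(E)-3-(3,4-dimethoxyphenyl)prop-2-en-1-yl]-3-hydroxypropyl (Z)-2-(hydroxymethyl)but-2-enoate. The two stereocentres are syn in the aldol sense, the styrene is E, and the acyl group is the Z (angelate-type) isomer.

## Retrosynthetic overview

1. The last bond made is the ester C–O bond between the primary hydroxyl of the free syn-1,3-diol and a (Z)-2-(hydroxymethyl)but-2-enoyl donor, with no protecting groups.
2. The donor is the strained (Z)-3-ethylideneoxetan-2-one, closed in the flask from (Z)-2-iodobut-2-en-1-ol and CO and then opened at its acyl carbon by the diol. The iodo alcohol comes from crotonaldehyde in two steps, which fixes the Z alkene.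
3. The diol comes from an Evans syn-aldol adduct of an N-acyl oxazolidinone with veratraldehyde (sets both stereocentres), followed by reductive removal of the auxiliary.
4. The E-styrenyl chain of the imide comes from cross-metathesis of the N-pent-4-enoyl oxazolidinone with 3,4-dimethoxystyrene.
5. Rings: both arenes are bought. The only ring made is the transient four-membered lactone, formed and opened within the last step.

Assumption: a one-pot operation that runs through a compound that is not isolated counts as one step.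

## Route

Step 1
Reactants: 1 (S)-4-benzyloxazolidin-2-one; 2 pent-4-enoyl chloride
Product: 3 (S)-4-benzyl-3-(pent-4-enoyl)oxazolidin-2-one
Conditions: Et3N (1.5 equiv), DMAP (10 mol%), CH2Cl2, 0 °C to rt
Reagents that add atoms: none
Why: DMAP-catalysed N-acylation (nucleophilic acyl substitution) of the oxazolidinone by the acid chloride, in which the auxiliary stereocentre takes no part.

Step 2
Reactants: 3 (S)-4-benzyl-3-(pent-4-enoyl)oxazolidin-2-one; 4 3,4-dimethoxystyrene
Product: 5 (S)-4-benzyl-3-[(E)-5-(3,4-dimethoxyphenyl)pent-4-enoyl]oxazolidin-2-one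
Conditions: second-generation Grubbs catalyst (H2IMes)(PCy3)Cl2Ru=CHPh (3 mol%), 4 (3 equiv), CH2Cl2, 40 °C
Reagents that add atoms: none
Why: Olefin cross-metathesis of a terminal alkene with a styrene is driven by loss of ethylene and gives the conjugated disubstituted alkene as the E isomer under thermodynamic control, and the imide is tolerated.

Step 3
Reactants: 5 (S)-4-benzyl-3-[(E)-5-(3,4-dimethoxyphenyl)pent-4-enoyl]oxazolidin-2-one; 6 3,4-dimethoxybenzaldehyde
Product: 9 (S)-4-benzyl-3-[(2S,3S)-3-(3,4-dimethoxyphenyl)-2-[(E)-3-(3,4-dimethoxyphenyl)prop-2-en-1-yl]-3-hydroxypropanoyl]oxazolidin-2-one, via dibutylboron Z-enolate 7 (not isolated), via dibutylboron aldolate 8 (not isolated)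
Conditions: Bu2BOTf (1.2 equiv), i-Pr2NEt (1.4 equiv), CH2Cl2, 0 °C; then 6 (1.3 equiv), −78 to 0 °C; then pH 7 buffer (NaH2PO4/Na2HPO4), MeOH, 30% H2O2, 0 °C
Reagents that add atoms: dibutylboron triflate, CCCCB(CCCC)OS(=O)(=O)C(F)(F)F (its Bu2B group is carried by 7 and 8 only and is cleaved in the work-up)
Why: Evans boron syn-aldol reaction, in which the Z-enolate 7 reacts through a Zimmerman–Traxler chair with the imide carbonyl turned away from the enolate oxygen, so the aldehyde adds to the enolate face opposite the benzyl group and both new stereocentres are set as (2S,3S) syn.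

Step 4
Reactants: 9 (S)-4-benzyl-3-[(2S,3S)-3-(3,4-dimethoxyphenyl)-2-[(E)-3-(3,4-dimethoxyphenyl)prop-2-en-1-yl]-3-hydroxypropanoyl]oxazolidin-2-one
Product: 10 (1S,2R)-1-(3,4-dimethoxyphenyl)-2-[(E)-3-(3,4-dimethoxyphenyl)prop-2-en-1-yl]propane-1,3-diol
Conditions: LiBH4 (2 equiv), MeOH (2 equiv), THF, 0 °C
Reagents that add atoms: none
Why: Hydride reductive cleavage of the N-acyl oxazolidinone, in which LiBH4 attacks the exocyclic acyl carbonyl and reduces it to the primary alcohol while releasing the auxiliary, without touching either stereocentre or the alkene (the descriptor at the former alpha carbon changes from S to R only because the priorities change).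

Step 5
Reactants: 11 (E)-but-2-enal
Product: 12 (Z)-2-iodobut-2-enal
Conditions: I2 (1.5 equiv), K2CO3 (1.2 equiv), DMAP (20 mol%), THF/H2O (1:1), rt, dark
Reagents that add atoms: iodine, [I][I]
Why: Alpha-iodination of an enal by an addition–elimination sequence of the Morita–Baylis–Hillman type (conjugate addition of DMAP, iodination of the enolate, E1cB loss of DMAP), which gives the Z-iodoenal with the methyl group trans to the formyl group.

Step 6
Reactants: 12 (Z)-2-iodobut-2-enal
Product: 13 (Z)-2-iodobut-2-en-1-ol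
Conditions: NaBH4, MeOH, 0 °C
Reagents that add atoms: none
Why: Chemoselective 1,2-hydride reduction of the aldehyde by NaBH4, which leaves the vinyl iodide and its Z geometry untouched.

Step 7
Reactants: 13 (Z)-2-iodobut-2-en-1-ol; 10 (1S,2R)-1-(3,4-dimethoxyphenyl)-2-[(E)-3-(3,4-dimethoxyphenyl)prop-2-en-1-yl]propane-1,3-diol
Product: 15 (2R,3S)-3-(3,4-dimethoxyphenyl)-2-[(E)-3-(3,4-dimethoxyphenyl)prop-2-en-1-yl]-3-hydroxypropyl (Z)-2-(hydroxymethyl)but-2-enoate (target), via (Z)-3-ethylideneoxetan-2-one 14 (not isolated)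
Conditions: 13 (1.5 equiv), Pd(OAc)2 (5 mol%), Xantphos (6 mol%), i-Pr2NEt (1.2 equiv relative to 13), CO (1 atm), PhMe (0.05 mol/L), 50 °C; filter through thiol-functionalised silica under Ar; then 10 (1.0 equiv), Ph2BOCH2CH2NH2 (10 mol%), i-Pr2NEt (20 mol%), PhMe/MeCN, 40 °C
Reagents that add atoms: carbon monoxide, [C-]#[O+]
Why: Proposed new method: a telescoped cyclocarbonylation and borinate-directed acyl transfer, in which the unprotected iodo alcohol is first closed to the strained lactone 14 (oxidative addition of the C–I bond to zerovalent palladium with retention, CO insertion, ring-closing acyl–oxygen reductive elimination), and the diol 10 is then bound as its tetracoordinate diphenylborinate chelate, whose less hindered primary oxygen attacks the lactone acyl carbon so that strain-driven acyl–oxygen cleavage forms the ester C–O bond and unveils the CH2OH group; the product's mono-alcohols cannot chelate boron, which suppresses over-acylation, and no event touches the trisubstituted alkene or the carbinol centres, so the Z geometry and both stereocentres are kept; the closest known reaction types are palladium-catalysed cyclocarbonylation of halo alcohols and 2-haloallylamines to lactones and alpha-methylene beta-lactams, acyl–oxygen alcoholysis of beta-lactones, and borinic-acid-catalysed regioselective acylation of diols by acyl chlorides (a beta-lactone has not served as the acyl donor there, and the sequence has not been run on a free 2-iodoallylic alcohol).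

## Compound list

1 | (S)-4-benzyloxazolidin-2-one | O=C1N[C@@H](Cc2ccccc2)CO1 | starting material
2 | pent-4-enoyl chloride | C=CCCC(=O)Cl | starting material
3 | (S)-4-benzyl-3-(pent-4-enoyl)oxazolidin-2-one | C=CCCC(=O)N1[C@@H](Cc2ccccc2)COC1=O | intermediate
4 | 3,4-dimethoxystyrene (4-ethenyl-1,2-dimethoxybenzene) | C=Cc1ccc(OC)c(OC)c1 | starting material
5 | (S)-4-benzyl-3-[(E)-5-(3,4-dimethoxyphenyl)pent-4-enoyl]oxazolidin-2-one | O=C(CC/C=C/c1ccc(OC)c(OC)c1)N1[C@@H](Cc2ccccc2)COC1=O | intermediate
6 | 3,4-dimethoxybenzaldehyde (veratraldehyde) | O=Cc1ccc(OC)c(OC)c1 | starting material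
7 | dibutylboron Z-enolate of 5, (S)-4-benzyl-3-[(1Z,4E)-1-[(dibutylboranyl)oxy]-5-(3,4-dimethoxyphenyl)penta-1,4-dien-1-yl]oxazolidin-2-one, formed in the flask | CCCCB(CCCC)O/C(=C\C/C=C/c1ccc(OC)c(OC)c1)N1[C@@H](Cc2ccccc2)COC1=O | intermediate
8 | dibutylboron aldolate, (S)-4-benzyl-3-[(2S,3S)-3-[(dibutylboranyl)oxy]-3-(3,4-dimethoxyphenyl)-2-[(E)-3-(3,4-dimethoxyphenyl)prop-2-en-1-yl]propanoyl]oxazolidin-2-one, formed in the flask | O=C(N1[C@@H](Cc2ccccc2)COC1=O)[C@@H](C/C=C/c1ccc(OC)c(OC)c1)[C@H](OB(CCCC)CCCC)c1ccc(OC)c(OC)c1 | intermediate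
9 | (S)-4-benzyl-3-[(2S,3S)-3-(3,4-dimethoxyphenyl)-2-[(E)-3-(3,4-dimethoxyphenyl)prop-2-en-1-yl]-3-hydroxypropanoyl]oxazolidin-2-one | O=C(N1[C@@H](Cc2ccccc2)COC1=O)[C@@H](C/C=C/c1ccc(OC)c(OC)c1)[C@H](O)c1ccc(OC)c(OC)c1 | intermediate
10 | (1S,2R)-1-(3,4-dimethoxyphenyl)-2-[(E)-3-(3,4-dimethoxyphenyl)prop-2-en-1-yl]propane-1,3-diol | OC[C@@H](C/C=C/c1ccc(OC)c(OC)c1)[C@H](O)c1ccc(OC)c(OC)c1 | intermediate
11 | (E)-but-2-enal (crotonaldehyde) | C/C=C/C=O | starting material
12 | (Z)-2-iodobut-2-enal | C/C=C(\I)C=O | intermediate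
13 | (Z)-2-iodobut-2-en-1-ol | C/C=C(\I)CO | intermediate
14 | (Z)-3-ethylideneoxetan-2-one, formed in the flask | C/C=C1\C(=O)OC1 | intermediate
15 | (2R,3S)-3-(3,4-dimethoxyphenyl)-2-[(E)-3-(3,4-dimethoxyphenyl)prop-2-en-1-yl]-3-hydroxypropyl (Z)-2-(hydroxymethyl)but-2-enoate | C/C=C(/CO)C(=O)OC[C@@H](C/C=C/c1ccc(OC)c(OC)c1)[C@H](O)c1ccc(OC)c(OC)c1 | target

## Step count and risks

Total steps: 7. Longest linear sequence: 5 (steps 1, 2, 3, 4 and 7); steps 5 and 6 form the second branch.

**Step 7 (the proposed new step).** The lactone 14 may oligomerise or be ionised at its allylic C–O bond by zerovalent palladium before it is used. The borinate may also be too weak a nucleophile, or may attack the ring CH2 instead of the acyl carbon. The fallback uses known chemistry only; it sets out from 13 (and uses 10) and comes back to the route at 15. Silylation of 13 (TBSCl, imidazole, DMF) gives (Z)-tert-butyl[(2-iodobut-2-en-1-yl)oxy]dimethylsilane F1. Palladium-catalysed hydroxycarbonylation with retention of geometry (Pd(OAc)2, PPh3, CO 1 atm, H2O, Et3N, DMF, 50 °C) gives (Z)-2-{[(tert-butyldimethylsilyl)oxy]methyl}but-2-enoic acid F2. Carbodiimide esterification at the primary hydroxyl of 10 (EDC·HCl, DMAP 10 mol%, CH2Cl2, 0 °C) gives (2R,3S)-3-(3,4-dimethoxyphenyl)-2-[(E)-3-(3,4-dimethoxyphenyl)prop-2-en-1-yl]-3-hydroxypropyl (Z)-2-{[(tert-butyldimethylsilyl)oxy]methyl}but-2-enoate F3. Buffered desilylation (HF·pyridine, pyridine, THF, 0 °C) then gives 15.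

**Step 2.** The cross-metathesis may stall, or give homodimers and some Z isomer. The fallback sets out from 3 and comes back at 5, and it makes no new compound (F0). A Mizoroki–Heck arylation of 3 with purchased 4-iodo-1,2-dimethoxybenzene (Pd(OAc)2, P(o-tol)3, Et3N, MeCN, 80 °C) gives 5 directly, with the E alkene set by syn beta-hydride elimination. A minor alkene-migration isomer is removed by chromatography.

**Step 3.** The electron-rich styrene of 5 may not tolerate the boron triflate or the peroxide work-up, and the electron-rich aldehyde may react slowly. The fallback changes the order of events; it sets out from 3 (step 2 is then not run) and comes back at 9. The boron aldol is run on the styrene-free imide 3 (Bu2BOTf, i-Pr2NEt, CH2Cl2; then 6; H2O2 work-up). It passes through the dibutylboron Z-enolate of 3, (S)-4-benzyl-3-[(Z)-1-[(dibutylboranyl)oxy]penta-1,4-dien-1-yl]oxazolidin-2-one F4, and the dibutylboron aldolate (S)-4-benzyl-3-[(2S,3S)-3-[(dibutylboranyl)oxy]-3-(3,4-dimethoxyphenyl)-2-(prop-2-en-1-yl)propanoyl]oxazolidin-2-one F5. This gives (S)-4-benzyl-3-[(2S,3S)-3-(3,4-dimethoxyphenyl)-3-hydroxy-2-(prop-2-en-1-yl)propanoyl]oxazolidin-2-one F6. The styrene is attached afterwards by cross-metathesis of F6 with 4 (second-generation Grubbs catalyst (H2IMes)(PCy3)Cl2Ru=CHPh, CH2Cl2, 40 °C), which gives 9.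

## Further compounds

F1 | step 7 | (Z)-tert-butyl[(2-iodobut-2-en-1-yl)oxy]dimethylsilane | C/C=C(\I)CO[Si](C)(C)C(C)(C)C
F2 | step 7 | (Z)-2-{[(tert-butyldimethylsilyl)oxy]methyl}but-2-enoic acid | C/C=C(/CO[Si](C)(C)C(C)(C)C)C(=O)O
F3 | step 7 | (2R,3S)-3-(3,4-dimethoxyphenyl)-2-[(E)-3-(3,4-dimethoxyphenyl)prop-2-en-1-yl]-3-hydroxypropyl (Z)-2-{[(tert-butyldimethylsilyl)oxy]methyl}but-2-enoate | C/C=C(/CO[Si](C)(C)C(C)(C)C)C(=O)OC[C@@H](C/C=C/c1ccc(OC)c(OC)c1)[C@H](O)c1ccc(OC)c(OC)c1
F0 | step 2 | none | none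
F4 | step 3 | (S)-4-benzyl-3-[(Z)-1-[(dibutylboranyl)oxy]penta-1,4-dien-1-yl]oxazolidin-2-one | CCCCB(CCCC)O/C(=C\CC=C)N1[C@@H](Cc2ccccc2)COC1=O
F5 | step 3 | (S)-4-benzyl-3-[(2S,3S)-3-[(dibutylboranyl)oxy]-3-(3,4-dimethoxyphenyl)-2-(prop-2-en-1-yl)propanoyl]oxazolidin-2-one | O=C(N1[C@@H](Cc2ccccc2)COC1=O)[C@@H](CC=C)[C@H](OB(CCCC)CCCC)c1ccc(OC)c(OC)c1
F6 | step 3 | (S)-4-benzyl-3-[(2S,3S)-3-(3,4-dimethoxyphenyl)-3-hydroxy-2-(prop-2-en-1-yl)propanoyl]oxazolidin-2-one | O=C(N1[C@@H](Cc2ccccc2)COC1=O)[C@@H](CC=C)[C@H](O)c1ccc(OC)c(OC)c1
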